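The north flask cannot carry its 0.10 M of starting complex through to complex with three exchanged: each complex takes 3 incoming ligand, and the 0.150 M charged pays for 0.0500 M. North holds 0.500 of what it needs. That ratio, incoming ligand charged over what full exchange of the starting complex charged takes, is the cover C, with c for a charge:

C = c(incoming ligand) / (3 c(starting complex))

north-east 2.00, east 1.00, north 0.500, blue 2.94, grey 0.581

| flask | starting complex | incoming ligand | remark | time |
|---|---|---|---|---|
| blue | 0.017 M | 0.15 M | run made earlier |  |
| grey | 0.086 M | 0.15 M | run made earlier |  |
| north-east | 0.025 M | 0.150 M |  | 1.5 h |
| east | 0.050 M | 0.150 M |  | 1.5 h |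
| north | 0.10 M | 0.150 M |  | 1.5 h |

| run | time / min | complex with three exchanged / % | starting complex / % |
|---|---|---|---|
| blue | 8.00 | 2 | 84 |
| blue | 12.0 | 0 | 79 |
| blue | 20.0 | 1 | 63 |
| blue | 30.0 | 2 | 52 |
| blue | 50.0 | 12 | 35 |
| blue | 90.0 | 23 | 20 |
| grey | 15.0 | 0 | 70 |
| grey | 30.0 | 3 | 61 |
| grey | 50.0 | 5 | 44 |
| grey | 60.0 | 0 | 44 |
| grey | 80.0 | 6 | 43 |
| grey | 90.0 | 10 | 45 |

(each reading ± 2 percentage points)

- a reading or a percentage of complex with three exchanged counts all its forms, free or not
- the concentration of complex with three exchanged that is asked is that of its free form alone
- "hardly changes" means that all values lie within two and a half points (for a concentration: within two and a half percent of the largest)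
- a reading of starting complex is of its free form alone

For whoever takes over the bench: grey and north lie below one, so there incoming ligand is the limiting reagent. I expect north to look like grey when you come, with starting complex flat near 44 %, and north-east to look like blue, whose starting complex read 20 % at 90.0 min. Do not stop north when its starting complex goes flat: in grey, complex with three exchanged still reached 10 % by 90.0 min.

As concentrations, the last readings of complex with three exchanged, 23 % in blue and 10 % in grey, are 0.00391 M and 0.00860 M, bound forms counted, so the free value stands lower. The row is charge times yield, and below C = one I do not trust it to keep climbing.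

1. [complex with three exchanged] (only what is free in solution) at the end for north-east, east, north, in this order
2. how the row runs (falls, then rises / hardly changes / rises all the way / rises, then falls / falls all the way)

The forecast gives 0.0052 M, 0.0075 M and 0.0082 M, a row that rises all the way, and says “The row rises, then flattens”. The flasks give 0.00460 M, 0.00610 M and 0.00577 M: the row rises, then falls.

    complex with two exchanged + incoming ligand ⇌ leaving ligand + complex with three exchanged (K = 19.2, k = 0.0843 L mol⁻¹ min⁻¹)
    complex with one exchanged + incoming ligand ⇌ leaving ligand + complex with two exchanged (K = 1.20, k = 0.214 L mol⁻¹ min⁻¹)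
    starting complex + complex with three exchanged ⇌ idle adduct, settled at all times (K = 6.90 L mol⁻¹)
    starting complex + incoming ligand ⇌ leaving ligand + complex with one exchanged (K = 0.845, k = 0.157 L mol⁻¹ min⁻¹)

Part of what holds north down is the consumption of incoming ligand: with incoming ligand held at its charge, north ends at 0.0163 M instead of 0.00577 M. North starts at C = 0.500 and keeps 43 % of its incoming ligand, a cover left of 0.213. North-east starts at 2.00 and keeps 75 %, a cover left of 1.50, and there the time allowed acts together with that consumption: 0.0213 M after 15.0 h, and 0.00614 M with the ligand held, against 0.00460 M.

(Readings and results are calculated from invented constants; scatter was added.)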